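## The problem

The target is an elemane-type lactone, and the elemane numbers are used throughout. The cyclohexane ring is C5–C10. C10 carries the methyl C14 and the vinyl group C1=C2. C5 carries the C4 arm with C3 and C15. C7 carries C11 with the lactone carbonyl C12 and the methylene C13. All six ring carbons are stereocentres and an α-methylene-γ-butyrolactone is fused cis across C7–C8. The seventh stereocentre, C4, lies outside the ring in a 2,2-disubstituted epoxy aldehyde.

With β defined as the ring face that bears the C10 methyl group, the methyl, the C4 arm on C5, C11 on C7, the lactone oxygen on C8 and the hydroxyl on C9 are all β. The vinyl group and the C6 isobutyrate are α. The absolute configuration is 4R,5S,6S,7S,8S,9R,10S.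

The quaternary centre C10 sits between two stereocentres and cannot be corrected once made. It must therefore be set by a neighbour, and C9 is the only one that can be bought as a single enantiomer in a simple ring. From there a relay is available:
- C9 can steer C10 (adjacent) and C8 (cis delivery of oxygen).
- An axial C8 hydroxyl can deliver hydride to C6 (1,3-anti).
- C5 and C7 flank C6 and can be set by protonation or equilibration while C6 is a ketone.
- C4 is too remote for the ring to control and needs a reagent.

The α-methylene lactone (a Michael acceptor), the epoxy aldehyde, the isobutyrate and the lactone rule out hydride, strong base and strong nucleophiles late in the route. The C15 oxidation level must therefore be adjusted early, and the epoxide and aldehyde made last.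

The feature that opens the synthesis is the chain C2=C1–C10–C5–C4=C3. This is a hexa-1,5-diene whose two central carbons are the ring carbons C10 and C5. Such a diene is the cycloreversion product of a bicyclo[2.2.0]hexane fused to the six-membered ring at C5–C10, and that in turn is the [2+2] adduct of a cyclohexenone C10=C5 double bond with a cyclobutene.

## Retrosynthesis

**Epoxy aldehyde.** The aldehyde of target 32 is taken back to the primary alcohol of epoxy alcohol 31, and the C4–O and C3–O bonds of the epoxide to the 2-substituted allylic alcohol 30. Nucleophilic epoxidation of the corresponding enal would leave C4 uncontrolled and would compete with the methylene lactone. A titanium–tartrate epoxidation reacts only at the allylic alcohol and sets C4 by reagent control. The forward reaction must stay non-basic after the epoxide is in place. The final oxidation must also spare the hindered C9 hydroxyl.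

**Lactone, isobutyrate and methylene.** Lactone diol 30 comes from silyl ether 29. The lactone C12–O8 bond of 29 is cut to dihydroxy acid 28, which arises from isobutyrate 27 by one acid treatment that removes the tert-butyl ester and the 8,9-acetonide. The C6 ester bond of 27 is cut to acrylate 26, and the C11=C13 bond of 26 to the saturated tert-butyl ester 23 (Mannich methylenation through 24 and 25). Methylenating the open ester before the isobutyrate is introduced keeps strong base away from both the isobutyrate and the finished lactone. The acetonide leaves the C6 hydroxyl as the only free one for acylation. Only the C8 hydroxyl (1,2-cis to the C7 arm) can lactonise, since C6 is acylated and C9 is 1,3-diequatorial to C7.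

**C6 and C8.** The C6–H bond of triol 22 is cut to dihydroxy ketone 21 (directed reduction). The C8 hydroxyl of 21 is traced to the C8–O bond of epoxy ketone 20, and the epoxide of 20 to hydroxy enone 19. Simple hydride reduction of a C6 ketone in this ring should give the wrong, axial 6β alcohol, because the axial C10 methyl blocks the β face. Epoxide opening by carbon nucleophiles would give a trans C7/C8 pair. The relay C9-OH → C8-O (hydroxyl-directed epoxidation) → C6-H (hydride delivered from the axial C8 hydroxyl) avoids both. C7 is set by axial protonation of the enolate released when the epoxide is opened reductively.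

**C7–C11.** Hydroxy enone 19 is the desilylated form of enone ester 18. The C7–C11 bond of 18 is cut to iodoenone 17 and a zinc ester enolate, and 17 goes back through enone 16 (via silyl enol ether 15) to ketone 14. Alkylating 14 first and dehydrogenating afterwards would leave the new double bond free to form toward C11. Dehydrogenation of 14 itself can only give C7=C8, because C10 is quaternary. The forward coupling must tolerate the silyl ethers and the two spectator alkenes.

**C15 oxidation level.** Ketone 14 comes from alcohol 13, diol 12 and trans keto acrylate 11 by reduction, primary silylation and re-oxidation. This costs three steps. It removes the acrylate before any enolate chemistry and settles the only hydride reduction of the route before the lactone, tert-butyl ester and isobutyrate exist.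

**C5 and the two alkenyl arms.** Trans keto acrylate 11 is the C5 epimer of cis keto acrylate 10, reached by enolisation next to the C6 ketone. In 10 the bonds C1–C4 and C2–C3 are reconnected to give the tricyclic photoadduct 9. This turns a ring with a quaternary centre and two different alkenyl groups into a strained tricycle made in one step. The forward opening must cleave the central and the distal bond of the bicyclo[2.2.0]hexane and leave C10 untouched.

**Key disconnection.** The bonds C10–C1 and C5–C4 of 9 are cut to enone 5 and cyclobutene ester 8. No alkylation or conjugate addition offers the quaternary centre with both a vinyl group and the correct neighbour in one operation. The forward reaction needs head-to-head orientation and attack on the enone face opposite the C9 silyloxy group.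

**Starting materials.** Enone 5 comes from alcohol 4, obtained by lipase resolution of racemate 3, which is made by γ-hydroxylation of 3-methylcyclohex-2-en-1-one 1 through dienyl acetate 2. Ester 8 comes from acid 7 and commercial bromo ester 6.

## Roads not taken

**Alternative 1:** The C8–C9 bond is cut. In the forward sense SmI2 reduces one aldehyde of the open-chain dialdehyde A2 to a ketyl that adds to the other, closing the cyclohexane as the cis-8,9-diol A1.
- Merits: the cis diol, which costs the chosen route a directed epoxidation and a reductive opening, is made in one step. A1 already carries the C7 acetate arm and a protected C6 oxygen, so the lactone is one acid treatment away. On ring oxygenation this road is better.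
- Weak points: A2 needs four contiguous stereocentres, one of them the quaternary C10 bearing an aldehyde, built by open-chain stereocontrol. Its C7 aldehyde is epimerisable and has a β-alkoxy group that can be eliminated. The sense of the diol relative to C7 and C10 rests on one cyclic transition state. A1 carries a plain isopropenyl group, so C15 must still be oxidised late in the presence of the other alkenes.
- Comparison: the chosen plan sets against this a two-step entry to the quaternary centre and both alkenyl arms from two small rings, with C15 already oxidised.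

**Alternative 2:** The C7–C8 bond and the lactone C12–O bond are cut. CrCl2 (divalent chromium) converts the Z allylic bromide A4 into an allylchromium species; C7 adds to the C8 aldehyde and the alkoxide closes the lactone, giving A3.
- Merits: carbocycle, lactone and exocyclic methylene arise in one operation with no separate methylenation. A3 is only a few steps from the target core. In step count after the key step this road is clearly shorter than the eleven steps the chosen plan spends between enone 16 and lactone 29.
- Weak points: A4 again needs the quaternary C10 and three further stereocentres from acyclic chemistry, with an α-silyloxy aldehyde that can epimerise at C9. Two new centres (C7, C8) must both come out cis to C9 in one closure whose outcome is not secured by any ring. The isopropenyl group still needs late oxidation to the epoxy aldehyde beside a methylene lactone.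
- Comparison: the chosen plan is longer but places each ring stereocentre by a separate, ring-based control element, and has no late allylic oxidation.

**Alternative 3:** The C5–C10 bond is cut. Mn(OAc)3 (trivalent manganese) oxidises the α-methyl β-keto ester A6 to the C10 radical, which closes onto the trisubstituted olefin; Cu(OAc)2 (divalent copper) turns the tertiary radical into the isopropenyl group, giving A5.
- Merits: ring, quaternary centre and isopropenyl group are formed in one step from a simple chain. The ketone ends at C9, which makes C8 easy to functionalise. This is an advantage over the chosen route, where C8 has to be reached through an enone from C6.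
- Weak points: C10 arrives with an ester that needs three steps to become the vinyl group. C7 and C8 are bare methylenes, so the whole lactone problem remains. C15 is unoxidised. The relative configuration of C5, C6 and C10 depends on 1,2-induction in a radical cyclisation.
- Comparison: the chosen plan delivers the vinyl group and the oxidised C4 arm directly, and takes C9 from a resolved alcohol.

Key step: step 7

Remark: the lipase is assumed to follow the usual rule for secondary alcohols (the methyl-bearing olefinic carbon acting as the larger substituent), so that the R alcohol is acetylated and the S alcohol is recovered.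

## Steps

Step 1
Reactants: 1 3-methylcyclohex-2-en-1-one
Product: 2 3-methylcyclohexa-1,3-dien-1-yl acetate
Conditions: isopropenyl acetate, TsOH·H2O (cat.), reflux with removal of acetone
Reagents that add atoms: isopropenyl acetate, CC(=C)OC(C)=O
Why: Acid-catalysed enol acetylation under equilibrating conditions should give the linearly conjugated dienyl acetate, the substrate for a vinylogous Rubottom oxidation.

Step 2
Reactants: 2 3-methylcyclohexa-1,3-dien-1-yl acetate
Product: 3 (±)-4-hydroxy-3-methylcyclohex-2-en-1-one
Conditions: mCPBA, CH2Cl2/H2O, 0 °C
Reagents that add atoms: 3-chloroperbenzoic acid, OOC(=O)c1cccc(Cl)c1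
Why: Vinylogous Rubottom oxidation: the peracid attacks the electron-rich distal double bond of the dienyl acetate and loss of the acetyl group returns the enone with oxygen on the γ-carbon, as in the classical 6-hydroxylation of steroidal dienol acetates.

Step 3
Reactants: 3 (±)-4-hydroxy-3-methylcyclohex-2-en-1-one
Product: 4 (S)-4-hydroxy-3-methylcyclohex-2-en-1-one
Conditions: Candida antarctica lipase B (immobilised), vinyl acetate, MTBE, 30 °C, stopped just past half conversion
Reagents that add atoms: none
Why: Lipase-catalysed kinetic resolution by irreversible transesterification; the R alcohol should be acetylated and the S alcohol, which becomes C9 of the target, recovered in high enantiomeric purity because conversion is taken past one half.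

Step 4
Reactants: 4 (S)-4-hydroxy-3-methylcyclohex-2-en-1-one
Product: 5 (S)-4-(tert-butyldimethylsilyloxy)-3-methylcyclohex-2-en-1-one
Conditions: TBSCl, imidazole, DMF, rt
Reagents that add atoms: tert-butyldimethylsilyl chloride, CC(C)(C)[Si](C)(C)Cl
Why: Standard imidazole-promoted silylation under conditions too mild to isomerise the γ-hydroxy enone; the bulky silyl ether is the group that shields one enone face in step 7.

Step 5
Reactants: 6 ethyl 1-bromocyclobutane-1-carboxylate
Product: 7 cyclobut-1-ene-1-carboxylic acid
Conditions: KOH (powdered), toluene, reflux; then aq. HCl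
Reagents that add atoms: potassium hydroxide, [K+].[OH-]
Why: E2 dehydrobromination with saponification in the same pot is the established entry to cyclobut-1-enecarboxylic acid.

Step 6
Reactants: 7 cyclobut-1-ene-1-carboxylic acid
Product: 8 methyl cyclobut-1-ene-1-carboxylate
Conditions: MeI, K2CO3, DMF, 0 °C to rt
Reagents that add atoms: iodomethane, CI
Why: SN2 O-alkylation of the carboxylate avoids the acid and heat that would polymerise the strained acrylate; the ester is stored cold and used in excess.

Step 7
Reactants: 5 (S)-4-(tert-butyldimethylsilyloxy)-3-methylcyclohex-2-en-1-one; 8 methyl cyclobut-1-ene-1-carboxylate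
Product: 9 cis-anti-cis head-to-head photoadduct, methyl 7-(tert-butyldimethylsilyloxy)-6-methyl-10-oxotricyclo[4.4.0.0(2,5)]decane-2-carboxylate
Conditions: hν (λ > 300 nm, Pyrex, medium-pressure Hg lamp), 8 (4 equiv), CH2Cl2, −20 °C; then basic Al2O3, CH2Cl2, rt
Reagents that add atoms: none
Why: Enone–alkene [2+2] photocycloaddition with a cyclobutene ester, a known reaction class for 3-methylcyclohexenones. The enone triplet bonds first from its β-carbon C10 to the unsubstituted cyclobutene carbon C1, giving a 1,4-diradical whose ester-stabilised centre C4 then closes onto the α-carbon C5. The new four-membered ring C10–C1–C4–C5 is closed by this stepwise diradical collapse, which is why a ring inaccessible to ground-state chemistry forms. Head-to-head orientation follows from the electron-poor alkene and the ester-stabilised radical, and it is the selectivity that places C4 on C5. C10 is set by approach to the enone face opposite the silyloxy group on the adjacent carbon C9, which gives the vinyl precursor α and the methyl β. C1 and C4 keep the cis geometry of the cyclobutene and take the anti arrangement because the four-membered ring approaches with its CH2 groups turned away from the cyclohexanone. C5 ends cis-fused, and the alumina treatment converts any trans-fused adduct to this isomer by enolisation. Only the regiochemistry and the C10 configuration matter afterwards, since C1 and C4 become sp2 in step 8 and C5 is reset in step 9.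

Step 8
Reactants: 9 cis-anti-cis photoadduct
Product: 10 cis keto acrylate, cyclohexan-6-one with 5α-[1-(methoxycarbonyl)vinyl], 10α-vinyl, 10β-methyl and 9β-OTBS groups
Conditions: toluene (dilute, BHT cat.), sealed tube, 180 °C
Reagents that add atoms: none
Why: Thermal cycloreversion of the bicyclo[2.2.0]hexane: the strained central C1–C4 bond, further weakened by the ester on C4, breaks to a cyclohexane-1,4-diyl that fragments across C2–C3, releasing C1=C2 as the vinyl group and C4=C3 as the acrylate. C5 and C10 are not involved, so their cis relation and the C10 configuration are kept; any ten-membered 1,5-diene formed by the other scission returns to the same product by Cope rearrangement.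

Step 9
Reactants: 10 cis keto acrylate
Product: 11 trans keto acrylate, cyclohexan-6-one with 5β-[1-(methoxycarbonyl)vinyl], 10α-vinyl, 10β-methyl and 9β-OTBS groups
Conditions: DBU (0.3 equiv), toluene, 40 °C; recovered cis epimer resubmitted
Reagents that add atoms: none
Why: Base-mediated epimerisation α to the C6 ketone; the trans isomer can hold the C5 arm, the vinyl group and the silyloxy group equatorial with only the C10 methyl axial (next to a carbonyl, so with a single syn-axial hydrogen), whereas the cis isomer must place either the arm or both the vinyl and silyloxy groups axial. Kinetic α-protonation of the dienolate keeps the double bond out of conjugation.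

Step 10
Reactants: 11 trans keto acrylate
Product: 12 diol, 5β-[1-(hydroxymethyl)vinyl]-10β-methyl-10α-vinyl-9β-OTBS-cyclohexan-6-ol (both C6 epimers)
Conditions: iBu2AlH (5 equiv), CH2Cl2, −78 to 0 °C; aq. KNaC4H4O6 work-up
Reagents that add atoms: none
Why: Hydride reduction of the enoate to the allylic alcohol (1,2-selective with iBu2AlH) and of the ketone; the C6 configuration is immaterial because C6 is re-oxidised in step 12.

Step 11
Reactants: 12 diol
Product: 13 C15 tert-butyldiphenylsilyl ether of 12 (C6 hydroxyl free)
Conditions: TBDPSCl, imidazole, CH2Cl2, 0 °C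
Reagents that add atoms: tert-butyldiphenylsilyl chloride, CC(C)(C)[Si](Cl)(c1ccccc1)c1ccccc1
Why: Silylation selective for the primary allylic hydroxyl over the hindered secondary one; the acid-stable TBDPS group can outlast removal of the C9 TBS group in step 16.

Step 12
Reactants: 13 C15 silyl ether alcohol
Product: 14 ketone, 5β-[1-(tert-butyldiphenylsilyloxymethyl)vinyl]-10β-methyl-10α-vinyl-9β-OTBS-cyclohexan-6-one
Conditions: Dess–Martin periodinane, CH2Cl2, rt
Reagents that add atoms: none
Why: Dess–Martin oxidation of a hindered secondary alcohol under near-neutral conditions, which leaves the epimerisable C5 centre and both silyl ethers alone.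

Step 13
Reactants: 14 ketone
Product: 16 enone, cyclohex-7-en-6-one with the substituents of 14, via silyl enol ether 15 (not isolated)
Conditions: LiN(iPr)2, Me3SiCl, THF, −78 °C; then Pd(OAc)2, MeCN, rt
Reagents that add atoms: none
Why: Saegusa–Ito dehydrogenation: kinetic deprotonation takes the unhindered C7 methylene and not the C5 methine beside the quaternary carbon, and β-hydride elimination from the palladium enolate gives the C7=C8 enone. No other enone is possible because C10 has no hydrogen.

Step 14
Reactants: 16 enone
Product: 17 7-iodo enone
Conditions: I2, pyridine, CH2Cl2, 0 °C to rt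
Reagents that add atoms: iodine, II
Why: Johnson α-iodination of a cyclohexenone by conjugate addition of pyridine, iodination of the enolate and elimination; isolated alkenes do not react under these conditions.

Step 15
Reactants: 17 7-iodo enone
Product: 18 enone ester, enone 16 carrying CH2CO2tBu on C7
Conditions: BrZnCH2CO2tBu (from tert-butyl bromoacetate and Zn, THF), Pd(PPh3)4 (5 mol %), THF, 45 °C
Reagents that add atoms: tert-butyl bromoacetate, CC(C)(C)OC(=O)CBr
Why: Negishi-type coupling of a Reformatsky reagent with an alkenyl iodide forms C7–C11 at an sp2 carbon; zinc enolates are too weakly basic and nucleophilic to attack the enone or the silyl ethers.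

Step 16
Reactants: 18 enone ester
Product: 19 9β-hydroxy enone (18 without the TBS group)
Conditions: HF (48% aq.), MeCN, 0 °C
Reagents that add atoms: none
Why: Acidic desilylation removes the secondary TBS ether while the much more acid-stable primary TBDPS ether and the tert-butyl ester survive.

Step 17
Reactants: 19 9β-hydroxy enone
Product: 20 7β,8β-epoxy-9β-hydroxy ketone (epoxide cis to the C9 hydroxyl, CH2CO2tBu on C7)
Conditions: t-BuOOH (in decane), benzyltrimethylammonium hydroxide (cat.), THF, −10 °C
Reagents that add atoms: tert-butyl hydroperoxide, CC(C)(C)OO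
Why: Hydroxyl-directed Weitz–Scheffer epoxidation: the peroxide anion is hydrogen-bonded to the free γ-hydroxyl and adds to C8 on the same face, so the C8–O bond is formed β, cis to the C9 oxygen. Only the enone is electrophilic enough to react, and catalytic base at low temperature should leave C5 and the acidic C11 hydrogens untouched.

Step 18
Reactants: 20 epoxy ketone
Product: 21 dihydroxy ketone, 8β,9β-dihydroxy-cyclohexan-6-one with 7β-CH2CO2tBu (H-7α)
Conditions: SmI2 (2.2 equiv), THF/MeOH, −90 °C
Reagents that add atoms: none
Why: Reductive cleavage of the Cα–O bond of an α,β-epoxy ketone by SmI2 gives the aldol with the C8 configuration of the epoxide. The samarium enolate is protonated at C7 from the α (axial) face, away from the axial C8 alkoxide, which puts the acetate arm β and equatorial.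

Step 19
Reactants: 21 dihydroxy ketone
Product: 22 6α,8β,9β-triol
Conditions: Me4NBH(OAc)3, MeCN/AcOH, −30 °C
Reagents that add atoms: none
Why: Evans–Saksena directed reduction: the reagent reduces ketones only after exchange onto a hydroxyl, and the axial C8 hydroxyl delivers hydride to the β face of C6, giving the equatorial 6α alcohol (1,3-anti diol) that external hydride would not give.

Step 20
Reactants: 22 triol
Product: 23 acetonide, 8,9-O-isopropylidene derivative of 22 with free 6α-hydroxyl
Conditions: 2,2-dimethoxypropane, PPTS (cat.), acetone, rt
Reagents that add atoms: 2,2-dimethoxypropane, COC(C)(C)OC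
Why: Acid-catalysed acetonide formation takes the cis-1,2-diol; the 6α,8β pair is 1,3-trans and cannot be bridged, so C6 is left as the only free hydroxyl.

Step 21
Reactants: 23 acetonide
Product: 26 acrylate, 23 with C11=C13H2 (tert-butyl 2-substituted acrylate), via Mannich base 24 (not isolated), via ammonium iodide 25 (not isolated)
Conditions: LiN(iPr)2 (2.3 equiv), THF, −78 °C; CH2=NMe2 I, −78 to 0 °C; then MeI, MeOH, rt; then NaHCO3 (aq.), CH2Cl2
Reagents that add atoms: Eschenmoser's salt, C=[N+](C)C.[I-]
Why: α-Methylenation by Mannich reaction of the ester enolate, quaternisation and mild Hofmann-type elimination. It is done on the tert-butyl ester, the only enolisable carbonyl present, so that no strong base is needed once the isobutyrate and lactone exist.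

Step 22
Reactants: 26 acrylate
Product: 27 isobutyrate, 6α-O-isobutyryl derivative of 26
Conditions: isobutyryl chloride, pyridine, DMAP (cat.), CH2Cl2, 0 °C to rt
Reagents that add atoms: isobutyryl chloride, CC(C)C(Cl)=O
Why: DMAP-catalysed acylation of the single free, equatorial secondary hydroxyl.

Step 23
Reactants: 27 isobutyrate
Product: 29 lactone silyl ether, cis-fused 8β,12-olide with 6α-isobutyrate, 9β-OH and C15 OTBDPS, via dihydroxy acid 28 (not isolated)
Conditions: CF3CO2H/CH2Cl2/H2O (10:10:1), 0 °C to rt
Reagents that add atoms: none
Why: Acidolysis of the tert-butyl ester and hydrolysis of the acetonide release a γ-hydroxy acid that lactonises spontaneously. Only the C8 hydroxyl is 1,2-cis to the acrylic acid arm, so the cis-fused α-methylene lactone is the only ring that can close, and the 1,3-trans isobutyrate cannot migrate.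

Step 24
Reactants: 29 lactone silyl ether
Product: 30 lactone diol, 29 with free C15 hydroxyl
Conditions: HF·pyridine, pyridine, THF, 0 °C to rt
Reagents that add atoms: none
Why: Buffered fluoride desilylation avoids the basic conditions that would add to the methylene lactone or move the acyl group.

Step 25
Reactants: 30 lactone diol
Product: 31 (4S)-3,4-epoxy alcohol
Conditions: Ti(OiPr)4 (10 mol %), L-(+)-diisopropyl tartrate (12 mol %), t-BuOOH, 4 Å molecular sieves, CH2Cl2, −20 °C; aq. citric acid work-up
Reagents that add atoms: tert-butyl hydroperoxide, CC(C)(C)OO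
Why: Sharpless asymmetric epoxidation of a 2-substituted allyl alcohol; the L-(+)-tartrate catalyst, which gives S-configured 2-substituted glycidols, sets C4 by reagent control. The vinyl group, the electron-poor methylene lactone and the remote C9 hydroxyl do not compete.

Step 26
Reactants: 31 epoxy alcohol
Product: 32 target, (4R,5S,6S,7S,8S,9R,10S)-epoxy aldehyde
Conditions: TEMPO (10 mol %), PhI(OAc)2, CH2Cl2, rt
Reagents that add atoms: none
Why: Oxoammonium oxidation selective for the primary alcohol over the hindered secondary C9 hydroxyl; the aldehyde has no α-hydrogen, so C4 cannot epimerise (its descriptor changes from S to R only because the priorities change).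

## Compound list

1 | 3-methylcyclohex-2-en-1-one | CC1=CC(=O)CCC1 | starting material
2 | 3-methylcyclohexa-1,3-dien-1-yl acetate | CC(=O)OC1=CC(C)=CCC1 | intermediate
3 | (±)-4-hydroxy-3-methylcyclohex-2-en-1-one | CC1=CC(=O)CCC1O | intermediate
4 | (S)-4-hydroxy-3-methylcyclohex-2-en-1-one | O=C1CC[C@H](O)C(C)=C1 | intermediate
5 | (S)-4-(tert-butyldimethylsilyloxy)-3-methylcyclohex-2-en-1-one | O=C1CC[C@H](O[Si](C)(C)C(C)(C)C)C(C)=C1 | intermediate
6 | ethyl 1-bromocyclobutane-1-carboxylate | CCOC(=O)C1(Br)CCC1 | starting material
7 | cyclobut-1-ene-1-carboxylic acid | OC(=O)C1=CCC1 | intermediate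
8 | methyl cyclobut-1-ene-1-carboxylate | COC(=O)C1=CCC1 | intermediate
9 | cis-anti-cis head-to-head photoadduct, methyl 7-(tert-butyldimethylsilyloxy)-6-methyl-10-oxotricyclo[4.4.0.0(2,5)]decane-2-carboxylate; new bonds C10–C1 and C5–C4 on the α face, C10 methyl and C9 OTBS β | O=C1CC[C@H](O[Si](C)(C)C(C)(C)C)[C@@]2(C)[C@@H]3CC[C@]3(C(=O)OC)[C@@H]12 | intermediate
10 | cis keto acrylate: cyclohexan-6-one with 5α-[1-(methoxycarbonyl)vinyl], 10α-vinyl, 10β-methyl, 9β-OTBS | C=C[C@@]1(C)[C@@H](C(=C)C(=O)OC)C(=O)CC[C@@H]1O[Si](C)(C)C(C)(C)C | intermediate
11 | trans keto acrylate: cyclohexan-6-one with 5β-[1-(methoxycarbonyl)vinyl], 10α-vinyl, 10β-methyl, 9β-OTBS | C=C[C@@]1(C)[C@H](C(=C)C(=O)OC)C(=O)CC[C@@H]1O[Si](C)(C)C(C)(C)C | intermediate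
12 | diol: 5β-[1-(hydroxymethyl)vinyl]-10β-methyl-10α-vinyl-9β-OTBS-cyclohexan-6-ol, both C6 epimers | C=C[C@@]1(C)[C@H](C(=C)CO)C(O)CC[C@@H]1O[Si](C)(C)C(C)(C)C | intermediate
13 | C15 tert-butyldiphenylsilyl ether of 12, C6 hydroxyl free | C=C[C@@]1(C)[C@H](C(=C)CO[Si](c2ccccc2)(c2ccccc2)C(C)(C)C)C(O)CC[C@@H]1O[Si](C)(C)C(C)(C)C | intermediate
14 | ketone: 5β-[1-(tert-butyldiphenylsilyloxymethyl)vinyl]-10β-methyl-10α-vinyl-9β-OTBS-cyclohexan-6-one | C=C[C@@]1(C)[C@H](C(=C)CO[Si](c2ccccc2)(c2ccccc2)C(C)(C)C)C(=O)CC[C@@H]1O[Si](C)(C)C(C)(C)C | intermediate
15 | C6=C7 trimethylsilyl enol ether of 14 | C=C[C@@]1(C)[C@H](C(=C)CO[Si](c2ccccc2)(c2ccccc2)C(C)(C)C)C(O[Si](C)(C)C)=CC[C@@H]1O[Si](C)(C)C(C)(C)C | intermediate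
16 | enone: 14 with a C7=C8 double bond | C=C[C@@]1(C)[C@H](C(=C)CO[Si](c2ccccc2)(c2ccccc2)C(C)(C)C)C(=O)C=C[C@@H]1O[Si](C)(C)C(C)(C)C | intermediate
17 | 7-iodo derivative of enone 16 | C=C[C@@]1(C)[C@H](C(=C)CO[Si](c2ccccc2)(c2ccccc2)C(C)(C)C)C(=O)C(I)=C[C@@H]1O[Si](C)(C)C(C)(C)C | intermediate
18 | enone ester: enone 16 with CH2CO2tBu on C7 | C=C[C@@]1(C)[C@H](C(=C)CO[Si](c2ccccc2)(c2ccccc2)C(C)(C)C)C(=O)C(CC(=O)OC(C)(C)C)=C[C@@H]1O[Si](C)(C)C(C)(C)C | intermediate
19 | 9β-hydroxy enone: 18 without the TBS group | C=C[C@@]1(C)[C@H](C(=C)CO[Si](c2ccccc2)(c2ccccc2)C(C)(C)C)C(=O)C(CC(=O)OC(C)(C)C)=C[C@@H]1O | intermediate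
20 | 7β,8β-epoxy-9β-hydroxy ketone, CH2CO2tBu on C7 | C=C[C@@]1(C)[C@H](C(=C)CO[Si](c2ccccc2)(c2ccccc2)C(C)(C)C)C(=O)[C@]3(CC(=O)OC(C)(C)C)O[C@@H]3[C@@H]1O | intermediate
21 | dihydroxy ketone: 8β,9β-dihydroxy-cyclohexan-6-one with 7β-CH2CO2tBu (H-7α) | C=C[C@@]1(C)[C@H](C(=C)CO[Si](c2ccccc2)(c2ccccc2)C(C)(C)C)C(=O)[C@H](CC(=O)OC(C)(C)C)[C@H](O)[C@@H]1O | intermediate
22 | 6α,8β,9β-triol with 7β-CH2CO2tBu | C=C[C@@]1(C)[C@H](C(=C)CO[Si](c2ccccc2)(c2ccccc2)C(C)(C)C)[C@@H](O)[C@H](CC(=O)OC(C)(C)C)[C@H](O)[C@@H]1O | intermediate
23 | 8,9-O-isopropylidene derivative of 22, 6α-hydroxyl free | C=C[C@@]1(C)[C@H](C(=C)CO[Si](c2ccccc2)(c2ccccc2)C(C)(C)C)[C@@H](O)[C@H](CC(=O)OC(C)(C)C)[C@@H]3OC(C)(C)O[C@H]13 | intermediate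
24 | Mannich base: 23 with CH2NMe2 on C11 (C11 epimers) | C=C[C@@]1(C)[C@H](C(=C)CO[Si](c2ccccc2)(c2ccccc2)C(C)(C)C)[C@@H](O)[C@H](C(CN(C)C)C(=O)OC(C)(C)C)[C@@H]3OC(C)(C)O[C@H]13 | intermediate
25 | trimethylammonium iodide of 24 | C=C[C@@]1(C)[C@H](C(=C)CO[Si](c2ccccc2)(c2ccccc2)C(C)(C)C)[C@@H](O)[C@H](C(C[N+](C)(C)C)C(=O)OC(C)(C)C)[C@@H]3OC(C)(C)O[C@H]13.[I-] | intermediate
26 | acrylate: 23 with C11=C13H2 (tert-butyl ester) | C=C[C@@]1(C)[C@H](C(=C)CO[Si](c2ccccc2)(c2ccccc2)C(C)(C)C)[C@@H](O)[C@H](C(=C)C(=O)OC(C)(C)C)[C@@H]3OC(C)(C)O[C@H]13 | intermediate
27 | 6α-isobutyrate of 26 | C=C[C@@]1(C)[C@H](C(=C)CO[Si](c2ccccc2)(c2ccccc2)C(C)(C)C)[C@@H](OC(=O)C(C)C)[C@H](C(=C)C(=O)OC(C)(C)C)[C@@H]3OC(C)(C)O[C@H]13 | intermediate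
28 | dihydroxy acid: 27 without the acetonide and the tert-butyl group | C=C[C@@]1(C)[C@H](C(=C)CO[Si](c2ccccc2)(c2ccccc2)C(C)(C)C)[C@@H](OC(=O)C(C)C)[C@H](C(=C)C(=O)O)[C@H](O)[C@@H]1O | intermediate
29 | cis-fused 8β,12-olide (α-methylene lactone) with 6α-isobutyrate, 9β-OH, C15 OTBDPS | C=C[C@@]1(C)[C@H](C(=C)CO[Si](c2ccccc2)(c2ccccc2)C(C)(C)C)[C@@H](OC(=O)C(C)C)[C@@H]3C(=C)C(=O)O[C@@H]3[C@@H]1O | intermediate
30 | lactone diol: 29 with free C15 hydroxyl | C=C[C@@]1(C)[C@H](C(=C)CO)[C@@H](OC(=O)C(C)C)[C@@H]2C(=C)C(=O)O[C@@H]2[C@@H]1O | intermediate
31 | (4S)-3,4-epoxy alcohol | C=C[C@@]1(C)[C@H]([C@]2(CO)CO2)[C@@H](OC(=O)C(C)C)[C@@H]2C(=C)C(=O)O[C@@H]2[C@@H]1O | intermediate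
32 | target, (4R,5S,6S,7S,8S,9R,10S) | C=C[C@@]1(C)[C@H]([C@]2(C=O)CO2)[C@@H](OC(=O)C(C)C)[C@@H]2C(=C)C(=O)O[C@@H]2[C@@H]1O | target

## Step count and risk

Total: 26 steps. Longest linear sequence: 24 steps (steps 1–4 and 7–26); steps 5 and 6 make the second component.

Least certain steps:

**Step 7 (key step).** The likely failures are erosion of facial selectivity (attack syn to the silyloxy group, which would give the wrong C10), partial head-to-tail addition, and loss of the cyclobutene ester to dimerisation. In step 8 the same material could leak through the ten-membered diene and lose C10 integrity. Fallback, which keeps the same two bonds and the same four-membered ring but avoids both the cyclobutene ester and the thermolysis: enone 5 is irradiated with methyl propiolate to give the cyclobutene adduct F1, with C10–C1 and C5–C4 formed as before. Ring-opening metathesis of its C1=C4 bond with ethylene (second-generation Hoveyda–Grubbs catalyst, CH2Cl2, rt) then delivers the vinyl and acrylate arms directly and arrives at 10.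

**Step 9.** The thermodynamic preference for the trans epimer may be small, and prolonged base may move the C3=C4 double bond into conjugation with the ketone. Fallback, which replaces free equilibration by a ring-constrained trap: 10 is desilylated (aq. HF, MeCN) to the hydroxy keto ester F2. With DBU in warm toluene C5 equilibrates, and only the 5β epimer, whose arm is cis to the C9 hydroxyl, can close to the bridged δ-lactone F3, which drains the equilibrium. Acid-catalysed methanolysis (CSA, MeOH), under which enolisation is slow, gives the trans hydroxy keto ester F4, and silylation (TBSOTf, 2,6-lutidine) returns to 11.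

**Step 17.** The peroxide may attack the α face if the axial C10 methyl outweighs the hydroxyl direction, and base may isomerise the enone toward C11 or the γ-hydroxy enone to a 1,4-dione. Fallback, which delivers the C8 oxygen through a tether: 19 is treated with PhB(OH)2 and a catalytic amine. The boronic hemiester on the C9 oxygen adds its B–OH oxygen to C8 in an intramolecular oxa-Michael reaction that can only give the cis-fused cyclic boronate F5. Exchange with pinacol releases the diol and returns to 21.

**Step 19.** Internal hydride delivery may be slowed by chelation of boron to the cis-8,9-diol or by the crowded β face, leaving ketone or giving the 6β alcohol. Fallback, which reaches C6 by inversion: 21 is converted to the acetonide F6. LiBH(sBu)3 gives the axial 6β alcohol F7 by attack from the open α face. Mitsunobu inversion with 4-nitrobenzoic acid (PPh3, DIAD) gives the 6α ester F8, and methanolysis (K2CO3, MeOH) returns to 23.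

## Further compounds

F1 | step 7 | cyclobutene photoadduct, methyl 5-(tert-butyldimethylsilyloxy)-6-methyl-2-oxobicyclo[4.2.0]oct-7-ene-8-carboxylate, cis-fused, cyclobutene anti to OTBS | O=C1CC[C@H](O[Si](C)(C)C(C)(C)C)[C@@]2(C)C=C(C(=O)OC)[C@@H]12
F2 | step 9 | cis hydroxy keto ester, 10 without the TBS group | C=C[C@@]1(C)[C@@H](C(=C)C(=O)OC)C(=O)CC[C@@H]1O
F3 | step 9 | bridged δ-lactone between C15 and the C9 oxygen (5β arm), C6 ketone | C=C[C@@]1(C)[C@@H]2C(=C)C(=O)O[C@H]1CCC2=O
F4 | step 9 | trans hydroxy keto ester, 11 without the TBS group | C=C[C@@]1(C)[C@H](C(=C)C(=O)OC)C(=O)CC[C@@H]1O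
F5 | step 17 | cyclic 8β,9β-phenylboronate of dihydroxy ketone 21 | C=C[C@@]1(C)[C@H](C(=C)CO[Si](c2ccccc2)(c2ccccc2)C(C)(C)C)C(=O)[C@H](CC(=O)OC(C)(C)C)[C@@H]3OB(c4ccccc4)O[C@H]13
F6 | step 19 | 8,9-O-isopropylidene derivative of ketone 21 | C=C[C@@]1(C)[C@H](C(=C)CO[Si](c2ccccc2)(c2ccccc2)C(C)(C)C)C(=O)[C@H](CC(=O)OC(C)(C)C)[C@@H]3OC(C)(C)O[C@H]13
F7 | step 19 | 6β-alcohol, C6 epimer of 23 | C=C[C@@]1(C)[C@H](C(=C)CO[Si](c2ccccc2)(c2ccccc2)C(C)(C)C)[C@H](O)[C@H](CC(=O)OC(C)(C)C)[C@@H]3OC(C)(C)O[C@H]13
F8 | step 19 | 6α-(4-nitrobenzoate) of 23 | C=C[C@@]1(C)[C@H](C(=C)CO[Si](c2ccccc2)(c2ccccc2)C(C)(C)C)[C@@H](OC(=O)c4ccc(cc4)[N+](=O)[O-])[C@H](CC(=O)OC(C)(C)C)[C@@H]3OC(C)(C)O[C@H]13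
A1 | alternative 1 | cis-8,9-diol cyclohexane with C7 tert-butyl acetate arm, C6 PMB ether and C5 isopropenyl group | C=C[C@@]1(C)[C@H](C(C)=C)[C@@H](OCc2ccc(OC)cc2)[C@H](CC(=O)OC(C)(C)C)[C@H](O)[C@@H]1O
A2 | alternative 1 | open-chain C8,C9-dialdehyde precursor of A1 | C=C[C@](C)(C=O)[C@H](C(C)=C)[C@@H](OCc1ccc(OC)cc1)[C@H](CC(=O)OC(C)(C)C)C=O
A3 | alternative 2 | bicyclic α-methylene lactone with C6 OTES and C9 OTBS | C=C[C@@]1(C)[C@H](C(C)=C)[C@@H](O[Si](CC)(CC)CC)[C@@H]2C(=C)C(=O)O[C@@H]2[C@@H]1O[Si](C)(C)C(C)(C)C
A4 | alternative 2 | open-chain Z 2-(bromomethyl)enoate with C8 aldehyde, precursor of A3 | C=C[C@](C)([C@@H](O[Si](C)(C)C(C)(C)C)C=O)[C@H](C(C)=C)[C@@H](O[Si](CC)(CC)CC)/C=C(\CBr)C(=O)OC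
A5 | alternative 3 | 2-methyl-2-carbomethoxy-3-isopropenyl-4-silyloxycyclohexanone | COC(=O)[C@@]1(C)[C@H](C(C)=C)[C@@H](O[Si](C)(C)C(C)(C)C)CCC1=O
A6 | alternative 3 | open-chain α-methyl β-keto ester with trisubstituted olefin, precursor of A5 | COC(=O)C(C)C(=O)CC[C@H](O[Si](C)(C)C(C)(C)C)C=C(C)C
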